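In a one-step world with first-order loss, the fraction turned over depends on the product of a rate constant k and a time t, so the meeting on flasks east and south-west agreed to count that product in powers of ten.

| setting | ochre | east | south-west |
|---|---|---|---|
| starting material | 0.10 M | 0.10 M | 0.20 M |
| partner | 0.050 M | 0.0500 M | 0.200 M |
| free catalyst | 3 mM | 4.5 mM | 4.5 mM |
| temperature | 70 °C |  |  |
| remark | run made earlier | at 70 °C until 4.0 d, from then on at 30 °C | at 30 °C throughout |
| time |  | 8.0 d | 8.0 d |

- ochre (time / h: target / %, starting material / %): 6.00: 4.7, 92.7; 12.0: 13.2, 85.5; 15.0: 17.5, 82.4; 20.0: 22.7, 76.1; 30.0: 31.9, 66.0; 40.0: 39.3, 58.3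

(standard deviation of a reading: 1 percentage point)

- the earlier runs do not show what temperature does; that part of a forecast is a guess
- no earlier run changes the charge of free catalyst; that part of a forecast is a guess

- the flask that ends with the higher amount of target, in percent of the starting material charged, or "neither" when 2 percentage points or less lies between them (east / south-west / neither)
- final target, as a percentage of the starting material charged, in east
- final target, as a percentage of the starting material charged, in south-west

Minutes. The first speaker read the ochre run as a pseudo-first-order decay of the starting material and took k = 0.0135 h⁻¹ from its last reading, scatter included. I then proposed as the measure a flask's decades Λ, the base-ten logarithm of k·t, with k scaled in proportion to free catalyst, which I called a guess. A target fraction y then stands at Λ = log10(ln(1/(1−y))), taking target as turnover. For south-west's catalyst and time, held at 70 °C, I reckoned 0.589, south-west's decades before any cooling. I argued that east gets 0.288 decades in its 4.0 d at 70 °C, while the cap of 50.0% set by the partner, its limiting reagent if the two react one to one, needs −0.159, so east should reach that cap with a margin of 0.447 decades. South-west would match that cap at a cooling cost of 0.748 decades and pass it at a smaller cost, and since no run measures cooling, I gave no figure for south-west and named east only as a guess that the cost is larger.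

The forecaster then put east ahead (east), with 49% (45% to 52%) in east and 10% (3% to 25%) in south-west, saying: “Guessing Ea ≈ 80 kJ/mol slows the reaction about 40-fold”. I noted that this south-west figure stands at −0.977 decades, a cooling cost of 1.57.

The flasks gave 48.7% in east and 0.962% in south-west, so east holds more target.

    partner + free catalyst → catalyst intermediate A (k = 73.0 L mol⁻¹ h⁻¹, Ea = 54.0 kJ mol⁻¹)
    catalyst intermediate D → catalyst intermediate E (k = 0.740 h⁻¹, Ea = 119 kJ mol⁻¹)
    catalyst intermediate E ⇌ free catalyst + target (K = 0.0450 M, k = 54.0 h⁻¹, Ea = 92.0 kJ mol⁻¹, ΔH = −21.0 kJ mol⁻¹)
    catalyst intermediate A → by-product + catalyst intermediate B (k = 15.0 h⁻¹, Ea = 103 kJ mol⁻¹)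
    starting material + catalyst intermediate C → catalyst intermediate D (k = 34.0 L mol⁻¹ h⁻¹, Ea = 50.0 kJ mol⁻¹)
    catalyst intermediate B → catalyst intermediate C (k = 3.30 h⁻¹, Ea = 96.0 kJ mol⁻¹)
    (constants at 70 °C)

South-west's 0.962% reads as −2.01 decades, so cooling from 70 °C to 30 °C cost 2.60 decades from the 0.589 carried, more than the forecast's 1.57. Taking that cost in proportion to the change in reciprocal absolute temperature, the neighbouring flask, south-west repeated at 55 °C, stands at −0.313 decades, which is 38.5% of target. That neighbouring flask gave 36.5% of target.

(The data are simulated with constants of no real substance.)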